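**Plan**

Benzofuran numbering is used (O1, C2, C3, C3a, C4 to C7, C7a). Ring A is the fused benzene ring, ring B the dihydrofuran, ring C the 3,4,5-trimethoxyphenyl group. The retrosynthesis first removes a protecting group on O6, then cuts the C5–allyl bond, then cuts O1–C2 and C3–C3a of ring B together, and last cuts the ring C–propenyl bond.
Enabling feature: C2 is benzylic to ring C, whose para-methoxy group can carry a cation at C2 as a quinone-methide oxonium ion, and O1 sits on C7a next to C3a. Raising ring A to the quinone level with a helper oxygen at C5 (para to O1) makes C3a electrophilic. O1 then becomes a carbonyl oxygen that closes on C2 as soon as the C3–C3a bond exists.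
Forward order: (E)-isoelemicin and 2-isopropoxy-1,4-benzoquinone are made in one step each. Their union builds ring B and re-aromatises ring A in a single operation, copying the biogenetic C8–aryl coupling and quinone methide capture.
Helpers: the C5 hydroxyl group left by the quinone becomes a triflate and is replaced by allyl. The isopropyl group on O6, which steers the regiochemistry by chelation, is removed last.
Stereochemistry: C3 comes from the chiral titanium TADDOLate in the C–C bond formation. C2 follows from C3 and the E alkene through trans closure, and no later step touches either centre.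

Key step: step 3

Assumption: (R,R)-TADDOL is taken to shield the quinone face that leads to the (2S,3S) series. If the sense of induction is the opposite, the equally available (S,S)-TADDOL is used and nothing else changes.

**Step 1**
Reactants: 1 5-bromo-1,2,3-trimethoxybenzene; 2 (E)-prop-1-en-1-ylboronic acid
Product: 3 (E)-1,2,3-trimethoxy-5-(prop-1-en-1-yl)benzene ((E)-isoelemicin)
Conditions: Pd(PPh3)4 (cat.), K2CO3, 1,4-dioxane/H2O, 90 °C
Reagents that add atoms: none
Why: Suzuki–Miyaura coupling of an aryl bromide with an (E)-alkenylboronic acid runs with retention of alkene geometry, so the pure E geometry on which the trans C2/C3 relationship later depends is carried over from 2.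

**Step 2**
Reactants: 4 2-isopropoxyphenol
Product: 5 2-isopropoxy-1,4-benzoquinone
Conditions: (KSO3)2NO (2.2 equiv), KH2PO4, H2O/acetone, 0 °C to rt
Reagents that add atoms: potassium nitrosodisulfonate, [K+].[K+].[O]N(S(=O)(=O)[O-])S(=O)(=O)[O-]
Why: Teuber oxidation, in which one equivalent of the nitroxyl radical takes the phenolic hydrogen and a second delivers its oxygen to the free para position, should give the para-quinone while the isopropyl ether stays inert to this one-electron oxidant.

**Step 3**
Reactants: 3 (E)-isoelemicin; 5 2-isopropoxy-1,4-benzoquinone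
Product: 7 (2S,3S)-6-isopropoxy-3-methyl-2-(3,4,5-trimethoxyphenyl)-2,3-dihydrobenzofuran-5-ol, via benzylic cation titanium dienolate zwitterion 6 (not isolated)
Conditions: TiCl4/Ti(OiPr)4 (1:1) and (R,R)-TADDOL premixed (excess over 5), CH2Cl2, add 5 then 3 at −78 °C, warm to 0 °C; aq NaHCO3
Reagents that add atoms: none
Why: Mechanism: TiCl2(TADDOLate) chelates the C1 carbonyl oxygen and the isopropoxy oxygen of 5, the β-carbon of the propenyl group of 3 attacks quinone C5 (future C3a) to form C3–C3a, and this leaves zwitterion 6, a titanium dienolate joined to a benzylic cation at the future C2 that the para-methoxy group of ring C spreads out as a quinone-methide oxonium ion. The C4 carbonyl oxygen of 6 (future O1), made nucleophilic by the vinylogous isopropoxy group, adds to this cation and closes ring B in the 5-exo-trig mode, and loss of the proton at C3a restores aromatic ring A, so that 7 is freed on work-up. The closest known reaction type is the formal [3+2] cycloaddition of 2-alkoxy-1,4-benzoquinones with (E)-1-propenylarenes under tetravalent titanium Lewis acids, known also in enantioselective form with titanium TADDOLates, and it copies the biogenetic coupling of C8 of a propenylarene to an oxidised aryl ring followed by capture of the quinone methide by oxygen. C3 is set in the C–C bond formation by the ligand, whose aryl groups block one face of the chelated quinone while ring C lies over the quinone, so that one face of the alkene meets one face of C5. C2 is set by C3, because the oxygen closes on the face of the planar cation that places ring C anti to the C3 methyl group, and because closure is reversible under the Lewis acid, which lets the more stable trans isomer collect. The step needs attack at C5 and not at C3 or C6, which the chelate and the deactivation of the C4 carbonyl group as a vinylogous ester secure, and it needs closure through oxygen and not through a dienolate carbon, which is secured by warming (carbon closure is reversible) and by the secondary isopropyl group, which resists the chloride dealkylation that would make carbon closure permanent.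

**Step 4**
Reactants: 7 (2S,3S)-6-isopropoxy-3-methyl-2-(3,4,5-trimethoxyphenyl)-2,3-dihydrobenzofuran-5-ol
Product: 8 (2S,3S)-6-isopropoxy-3-methyl-2-(3,4,5-trimethoxyphenyl)-2,3-dihydrobenzofuran-5-yl trifluoromethanesulfonate
Conditions: Tf2O, pyridine, CH2Cl2, 0 °C
Reagents that add atoms: trifluoromethanesulfonic anhydride, O=S(=O)(OS(=O)(=O)C(F)(F)F)C(F)(F)F
Why: Routine O-sulfonylation of the phenol, the only acidic or nucleophilic site of 7, turns the helper oxygen at C5 into a leaving group for cross-coupling and touches no stereocentre.

**Step 5**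
Reactants: 8 the C5 triflate
Product: 9 (2S,3S)-5-allyl-6-isopropoxy-3-methyl-2-(3,4,5-trimethoxyphenyl)-2,3-dihydrobenzofuran
Conditions: allylSnBu3, Pd(PPh3)4 (cat.), LiCl (3 equiv), 1,4-dioxane, reflux
Reagents that add atoms: allyltributylstannane, C=CC[Sn](CCCC)(CCCC)CCCC
Why: In this Stille coupling of an aryl triflate, zerovalent palladium inserts into the aryl C–O bond, chloride from LiCl keeps the arylpalladium species fit for transmetalation, and allyl transfer from tin with reductive elimination puts the allyl group exactly where the helper oxygen stood, with no stereocentre involved.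

**Step 6**
Reactants: 9 the O6-isopropyl ether of the target
Product: 10 (2S,3S)-5-allyl-3-methyl-2-(3,4,5-trimethoxyphenyl)-2,3-dihydrobenzofuran-6-ol (target)
Conditions: BCl3 (1 M in CH2Cl2), CH2Cl2, −78 °C to −10 °C; then H2O
Reagents that add atoms: none
Why: In this Lewis-acid dealkylation of an aryl isopropyl ether, BCl3 binds the ether oxygen and the secondary alkyl group leaves as 2-chloropropane far faster than a methyl group can, a selectivity with close precedent next to 3,4,5-trimethoxyphenyl rings, and the low temperature should spare the allyl group and the O1–C2 bond.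

**Compound list**

1 | 5-bromo-1,2,3-trimethoxybenzene | COc1cc(Br)cc(OC)c1OC | starting material
2 | (E)-prop-1-en-1-ylboronic acid | C/C=C/B(O)O | starting material
3 | (E)-1,2,3-trimethoxy-5-(prop-1-en-1-yl)benzene, (E)-isoelemicin | C/C=C/c1cc(OC)c(OC)c(OC)c1 | intermediate
4 | 2-isopropoxyphenol | CC(C)Oc1ccccc1O | starting material
5 | 2-isopropoxy-1,4-benzoquinone | CC(C)OC1=CC(=O)C=CC1=O | intermediate
6 | benzylic cation titanium dienolate zwitterion (C3–C3a formed, O1–C2 still open; drawn without the metal; the ring CH centre is lost on aromatisation) | C[C@H]([CH+]c1cc(OC)c(OC)c(OC)c1)C1C=C([O-])C(OC(C)C)=CC1=O | intermediate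
7 | (2S,3S)-6-isopropoxy-3-methyl-2-(3,4,5-trimethoxyphenyl)-2,3-dihydrobenzofuran-5-ol | Oc1cc2c(cc1OC(C)C)O[C@H](c1cc(OC)c(OC)c(OC)c1)[C@H]2C | intermediate
8 | (2S,3S)-6-isopropoxy-3-methyl-2-(3,4,5-trimethoxyphenyl)-2,3-dihydrobenzofuran-5-yl trifluoromethanesulfonate | O=S(=O)(Oc1cc2c(cc1OC(C)C)O[C@H](c1cc(OC)c(OC)c(OC)c1)[C@H]2C)C(F)(F)F | intermediate
9 | (2S,3S)-5-allyl-6-isopropoxy-3-methyl-2-(3,4,5-trimethoxyphenyl)-2,3-dihydrobenzofuran | C=CCc1cc2c(cc1OC(C)C)O[C@H](c1cc(OC)c(OC)c(OC)c1)[C@H]2C | intermediate
10 | (2S,3S)-5-allyl-3-methyl-2-(3,4,5-trimethoxyphenyl)-2,3-dihydrobenzofuran-6-ol | C=CCc1cc2c(cc1O)O[C@H](c1cc(OC)c(OC)c(OC)c1)[C@H]2C | target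

Total step count: 6. Longest linear sequence: 5 (steps 1, 3, 4, 5, 6, or equally 2, 3, 4, 5, 6).

**Steps most likely to fail**

**Step 3.**
- Possible failures: closure of the zwitterion through a dienolate carbon instead of oxygen, cationic oligomerisation of the alkene, and incomplete facial selectivity at the quinone.
- The fallback sets out from 5 and comes back at 7. It builds C3 by enamine catalysis instead of cycloaddition.
- Propanal is α-arylated with 5 under a diphenylprolinol trimethylsilyl ether catalyst (the enantiomer that gives 3S; EtOH/H2O, low temperature). Attack is again at quinone C5, and aromatisation with hemiacetal closure gives the lactol (3S)-6-isopropoxy-3-methyl-2,3-dihydrobenzofuran-2,5-diol F1.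
- Excess 3,4,5-trimethoxyphenylmagnesium bromide (THF, −78 °C to 0 °C) adds to the open aldehyde form. This gives 2-[(2S)-1-hydroxy-1-(3,4,5-trimethoxyphenyl)propan-2-yl]-5-isopropoxybenzene-1,4-diol F2, and either carbinol epimer serves.
- Catalytic p-TsOH in CH2Cl2 ionises the benzylic alcohol, and the ortho phenol closes O1–C2 anti to the methyl group to give 7.

**Step 6.**
- Possible failures: competing Lewis-acid demethylation at the crowded para-methoxy group of ring C, ionisation of the O1–C2 bond followed by loss of the C3 proton, and acid-induced addition of the freed phenol to the allyl group.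
- The fallback sets out from 3 and comes back at 10. It replaces Lewis-acid unmasking by hydrogenolysis, done before any alkene is present.
- 2-(Benzyloxy)phenol is oxidised as in step 2 to 2-(benzyloxy)-1,4-benzoquinone F3.
- F3 is combined with 3 under the conditions of step 3 to give (2S,3S)-6-(benzyloxy)-3-methyl-2-(3,4,5-trimethoxyphenyl)-2,3-dihydrobenzofuran-5-ol F4.
- Tf2O/pyridine converts F4 into (2S,3S)-6-(benzyloxy)-3-methyl-2-(3,4,5-trimethoxyphenyl)-2,3-dihydrobenzofuran-5-yl trifluoromethanesulfonate F5.
- Hydrogenolysis (H2, Pd/C, EtOAc, no base) gives (2S,3S)-6-hydroxy-3-methyl-2-(3,4,5-trimethoxyphenyl)-2,3-dihydrobenzofuran-5-yl trifluoromethanesulfonate F6.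
- Stille allylation of F6 under the neutral conditions of step 5 gives 10 directly.

**Step 5.**
- Possible failures: slow oxidative addition into the electron-rich ortho-alkoxy triflate, hydrolysis of the triflate back to the phenol, and migration of the allyl double bond into conjugation at the temperature needed.
- The fallback sets out from 8 and comes back at 10. It makes the C5–allyl bond by a sigmatropic shift instead of cross-coupling.
- The triflate is reduced (Pd(OAc)2, dppf, HCO2H, Et3N, DMF, 70 °C) to (2S,3S)-6-isopropoxy-3-methyl-2-(3,4,5-trimethoxyphenyl)-2,3-dihydrobenzofuran F7.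
- BCl3 at low temperature gives (2S,3S)-3-methyl-2-(3,4,5-trimethoxyphenyl)-2,3-dihydrobenzofuran-6-ol F8.
- Allyl bromide and K2CO3 in acetone give (2S,3S)-6-(allyloxy)-3-methyl-2-(3,4,5-trimethoxyphenyl)-2,3-dihydrobenzofuran F9.
- Aromatic Claisen rearrangement (N,N-diethylaniline, about 190 °C) moves the allyl group to give 10. C5 should be preferred over C7, which is crowded between two oxygen atoms.

**Further compounds**

F1 | step 3 | (3S)-6-isopropoxy-3-methyl-2,3-dihydrobenzofuran-2,5-diol | C[C@@H]1C(O)Oc2cc(OC(C)C)c(O)cc21
F2 | step 3 | 2-[(2S)-1-hydroxy-1-(3,4,5-trimethoxyphenyl)propan-2-yl]-5-isopropoxybenzene-1,4-diol | C[C@H](C(O)c1cc(OC)c(OC)c(OC)c1)c1cc(O)c(OC(C)C)cc1O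
F3 | step 6 | 2-(benzyloxy)-1,4-benzoquinone | O=C1C=CC(=O)C(OCc2ccccc2)=C1
F4 | step 6 | (2S,3S)-6-(benzyloxy)-3-methyl-2-(3,4,5-trimethoxyphenyl)-2,3-dihydrobenzofuran-5-ol | Oc1cc2c(cc1OCc1ccccc1)O[C@H](c1cc(OC)c(OC)c(OC)c1)[C@H]2C
F5 | step 6 | (2S,3S)-6-(benzyloxy)-3-methyl-2-(3,4,5-trimethoxyphenyl)-2,3-dihydrobenzofuran-5-yl trifluoromethanesulfonate | O=S(=O)(Oc1cc2c(cc1OCc1ccccc1)O[C@H](c1cc(OC)c(OC)c(OC)c1)[C@H]2C)C(F)(F)F
F6 | step 6 | (2S,3S)-6-hydroxy-3-methyl-2-(3,4,5-trimethoxyphenyl)-2,3-dihydrobenzofuran-5-yl trifluoromethanesulfonate | O=S(=O)(Oc1cc2c(cc1O)O[C@H](c1cc(OC)c(OC)c(OC)c1)[C@H]2C)C(F)(F)F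
F7 | step 5 | (2S,3S)-6-isopropoxy-3-methyl-2-(3,4,5-trimethoxyphenyl)-2,3-dihydrobenzofuran | CC(C)Oc1ccc2c(c1)O[C@H](c1cc(OC)c(OC)c(OC)c1)[C@H]2C
F8 | step 5 | (2S,3S)-3-methyl-2-(3,4,5-trimethoxyphenyl)-2,3-dihydrobenzofuran-6-ol | Oc1ccc2c(c1)O[C@H](c1cc(OC)c(OC)c(OC)c1)[C@H]2C
F9 | step 5 | (2S,3S)-6-(allyloxy)-3-methyl-2-(3,4,5-trimethoxyphenyl)-2,3-dihydrobenzofuran | C=CCOc1ccc2c(c1)O[C@H](c1cc(OC)c(OC)c(OC)c1)[C@H]2C
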